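**Plan**

1. Target: oxolane ring A (O1, C2–C5) is all-cis, with guaiacyl ring B on C2, methyl groups on C3 and C4, and veratryl ring C on C5; the ring B oxygen carries the erythro chain C8(CH3)–C7(OH)–veratryl ring D.
2. Retrosynthetic cuts, in order: C7–H (ketone reduction), C7–ring D (aryl Grignard on a Weinreb amide), O–C8 (Mitsunobu), the C–H bonds at C2 and C3 (hydrogenation), C2=C3, then O1–C2 (ester) and C4–C5 (aldol).
3. Enabling feature: C2 and C3 are neighbours in ring A. C2 lies between O1 and ring B, so it can be the carbonyl carbon of a ring B aroyl ester on the C5 oxygen; C3 with its methyl can be the carbonyl carbon of a methyl ketone. Low-valent titanium joins these two carbons and closes ring A.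
4. Forward order: a syn-aldol builds C4–C5, the chain is taken to the methyl ketone and aroylated, ring A (the only ring formed) closes at C2=C3 and is hydrogenated, and the side chain is joined at the ring B phenol in the order O–C8, C7–ring D, C7–H.
5. Stereochemistry: C4 and C5 from the (R)-benzyloxazolidinone syn-aldol; C2 and C3 from syn hydrogen delivery to the face opposite the cis C4 methyl and C5 aryl; C8 from ethyl (R)-lactate with Mitsunobu inversion; C7 from chelation-controlled reduction of the C7 ketone.

Key step: step 5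

Remark: read from the SMILES, the oxolane is all-cis, (2S,3R,4S,5R), and the side chain is erythro, (7R,8S); C7 is the carbinol carbon, C8 the ether-bearing carbon and C9 its methyl group.

**Step 1**
Reactants: 1 veratraldehyde (3,4-dimethoxybenzaldehyde); 2 (R)-4-benzyl-3-propionyloxazolidin-2-one
Product: 4 (4R)-4-benzyl-3-[(2R,3R)-3-(3,4-dimethoxyphenyl)-3-hydroxy-2-methylpropanoyl]oxazolidin-2-one, via Z-boron enolate 3 (not isolated)
Conditions: Bu2BOTf, iPr2NEt, CH2Cl2, 0 °C; then 1, −78 → 0 °C; pH 7 buffer, MeOH, H2O2, 0 °C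
Reagents that add atoms: none
Why: Evans syn-aldol reaction: the Z-boron enolate 3 adds to the aldehyde through a chair-like Zimmerman–Traxler transition state in which the benzyl group of the auxiliary shields one enolate face, so the syn adduct with (2R,3R) configuration, the future C4 and C5, should form selectively.

**Step 2**
Reactants: 4 (4R)-4-benzyl-3-[(2R,3R)-3-(3,4-dimethoxyphenyl)-3-hydroxy-2-methylpropanoyl]oxazolidin-2-one
Product: 5 (2R,3R)-3-(3,4-dimethoxyphenyl)-3-hydroxy-N-methoxy-N,2-dimethylpropanamide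
Conditions: MeNH(OMe)·HCl, AlMe3, CH2Cl2, −20 → 0 °C; aq. potassium sodium tartrate
Reagents that add atoms: N,O-dimethylhydroxylamine hydrochloride, CNOC.Cl
Why: Transamination of the imide to the Weinreb amide by the aluminium amide made from AlMe3 and MeNH(OMe)·HCl is the standard auxiliary removal for such aldol adducts, the free β-hydroxyl directing attack to the exocyclic carbonyl as its aluminium alkoxide, and it touches neither stereocentre.

**Step 3**
Reactants: 5 (2R,3R)-3-(3,4-dimethoxyphenyl)-3-hydroxy-N-methoxy-N,2-dimethylpropanamide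
Product: 6 (3R,4R)-4-(3,4-dimethoxyphenyl)-4-hydroxy-3-methylbutan-2-one
Conditions: MeMgBr (3.5 equiv), THF, −20 → 0 °C; aq. NH4Cl
Reagents that add atoms: methylmagnesium bromide, C[Mg]Br
Why: Weinreb ketone synthesis: the N-methoxy-N-methyl amide accepts one methyl group only and frees the ketone on aqueous quench, so that the magnesium alkoxide of the benzylic alcohol never faces a carbonyl group and neither retro-aldol cleavage nor epimerisation of the α-carbon is expected.

**Step 4**
Reactants: 6 (3R,4R)-4-(3,4-dimethoxyphenyl)-4-hydroxy-3-methylbutan-2-one; 7 4-(benzyloxy)-3-methoxybenzoic acid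
Product: 9 (1R,2R)-1-(3,4-dimethoxyphenyl)-2-methyl-3-oxobutyl 4-(benzyloxy)-3-methoxybenzoate, via 4-(benzyloxy)-3-methoxybenzoyl chloride 8 (not isolated)
Conditions: 7, (COCl)2, DMF (cat.), CH2Cl2, 0 °C → rt, concentrate; then 6, pyridine, DMAP (cat.), CH2Cl2, 0 °C → rt
Reagents that add atoms: none
Why: Acylation of the secondary benzylic alcohol by the aroyl chloride 8 under nucleophilic catalysis by DMAP (acyl transfer by addition–elimination) needs only pyridine as base at 0 °C, mild enough that E1cB loss of the new aroyloxy group and retro-aldol cleavage should not compete, and it leaves both stereocentres as they are.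

**Step 5**
Reactants: 9 (1R,2R)-1-(3,4-dimethoxyphenyl)-2-methyl-3-oxobutyl 4-(benzyloxy)-3-methoxybenzoate
Product: 11 (4S,5R)-2-[4-(benzyloxy)-3-methoxyphenyl]-5-(3,4-dimethoxyphenyl)-3,4-dimethyl-4,5-dihydrofuran (C4 methyl and C5 aryl cis), via cyclic TiCl2 diolate 10 (not isolated)
Conditions: TiCl3 (6 equiv), Zn dust (12 equiv), DME, reflux, 2 h; pyridine (2 equiv); then 9 in DME by syringe pump over 12 h (final 0.005 M), reflux; cool, K2CO3, filter through basic Al2O3
Reagents that add atoms: none
Why: Proposed new method: electron transfer from the low-valent titanium surface to the methyl ketone should give a titanium-bound ketyl at C3, which adds to the carbonyl carbon C2 of the neighbouring aroyl ester and gives the cis-2,3-diolate 10; titanium then strips both oxygens, as in the second stage of a McMurry olefination, and leaves the C2=C3 enol ether. The closest known reaction type is the titanium-induced oxo-ester cyclisation of acyloxy enones and ortho-acyloxyaryl ketones to furans and benzofurans, together with the McMurry keto ester cyclisation; an aliphatic β-aroyloxy ketone has not been shown in this role. Ring A closes in the 5-exo-trig mode, C3 attacking the ester C=O whose oxygen stays outside the ring. No stereocentre is created, since C2 and C3 become trigonal, and C4 and C5 are carried through unchanged. The step needs ring closure to outrun pinacol dimerisation of the ketone, β-elimination of the aroyloxy group, enolisation at C4 and cleavage of the benzylic C5–O bond; slow addition at high dilution, the short tether that holds C2 within reach of the C3 ketyl, pre-reduction so that little Lewis-acidic TiCl3 remains, and the pyridine buffer are meant to secure this.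

**Step 6**
Reactants: 11 (4S,5R)-2-[4-(benzyloxy)-3-methoxyphenyl]-5-(3,4-dimethoxyphenyl)-3,4-dimethyl-4,5-dihydrofuran
Product: 13 4-[(2S,3R,4S,5R)-5-(3,4-dimethoxyphenyl)-3,4-dimethyloxolan-2-yl]-2-methoxyphenol, via debenzylated dihydrofuran 12 (not isolated)
Conditions: H2 (1–4 atm), 10% Pd/C, K2CO3 (cat.), EtOAc, rt
Reagents that add atoms: none
Why: Heterogeneous catalytic hydrogenation adds both hydrogens syn from the face of the enol ether opposite the cis C4 methyl and C5 aryl groups, which sets C2 as S and C3 as R and makes ring A all-cis, in line with the known all-cis reduction of 2,5-diaryl-3,4-dimethylfurans, while hydrogenolysis of the benzyl ether, expected to be the faster event, frees the phenol.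

**Step 7**
Reactants: 13 4-[(2S,3R,4S,5R)-5-(3,4-dimethoxyphenyl)-3,4-dimethyloxolan-2-yl]-2-methoxyphenol; 14 ethyl (R)-lactate
Product: 15 ethyl (2S)-2-{4-[(2S,3R,4S,5R)-5-(3,4-dimethoxyphenyl)-3,4-dimethyloxolan-2-yl]-2-methoxyphenoxy}propanoate
Conditions: PPh3, DIAD, THF, 0 °C → rt
Reagents that add atoms: none
Why: Mitsunobu etherification of a phenol with a lactate ester is an SN2 displacement at the activated secondary carbinol, so the (R)-lactate should give the (S)-aryloxypropanoate with clean inversion at C8 under neutral conditions that spare the acid-sensitive all-cis oxolane.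

**Step 8**
Reactants: 15 ethyl (2S)-2-{4-[(2S,3R,4S,5R)-5-(3,4-dimethoxyphenyl)-3,4-dimethyloxolan-2-yl]-2-methoxyphenoxy}propanoate
Product: 16 (2S)-2-{4-[(2S,3R,4S,5R)-5-(3,4-dimethoxyphenyl)-3,4-dimethyloxolan-2-yl]-2-methoxyphenoxy}-N-methoxy-N-methylpropanamide
Conditions: MeNH(OMe)·HCl, iPrMgCl, THF, −20 → −10 °C; aq. NH4Cl
Reagents that add atoms: N,O-dimethylhydroxylamine hydrochloride, CNOC.Cl
Why: Aminolysis of the ester by the chloromagnesium amide of N,O-dimethylhydroxylamine at −20 °C is a standard route to Weinreb amides that α-alkoxy esters survive without loss of configuration and that exposes the oxolane to no strong Lewis acid.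

**Step 9**
Reactants: 16 (2S)-2-{4-[(2S,3R,4S,5R)-5-(3,4-dimethoxyphenyl)-3,4-dimethyloxolan-2-yl]-2-methoxyphenoxy}-N-methoxy-N-methylpropanamide; 17 4-bromo-1,2-dimethoxybenzene
Product: 19 (2S)-1-(3,4-dimethoxyphenyl)-2-{4-[(2S,3R,4S,5R)-5-(3,4-dimethoxyphenyl)-3,4-dimethyloxolan-2-yl]-2-methoxyphenoxy}propan-1-one, via 3,4-dimethoxyphenylmagnesium bromide 18 (not isolated)
Conditions: 17, Mg, THF, rt; then 16, THF, −20 → 0 °C; aq. NH4Cl, 0 °C
Reagents that add atoms: none
Why: Weinreb ketone synthesis with an aryl Grignard reagent: the amide takes up one aryl group only and the aryl ketone appears only on the cold, buffered quench, so C8 next to the new carbonyl meets no base and should keep its configuration.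

**Step 10**
Reactants: 19 (2S)-1-(3,4-dimethoxyphenyl)-2-{4-[(2S,3R,4S,5R)-5-(3,4-dimethoxyphenyl)-3,4-dimethyloxolan-2-yl]-2-methoxyphenoxy}propan-1-one
Product: 20 (1R,2S)-1-(3,4-dimethoxyphenyl)-2-{4-[(2S,3R,4S,5R)-5-(3,4-dimethoxyphenyl)-3,4-dimethyloxolan-2-yl]-2-methoxyphenoxy}propan-1-ol (CNP0286615.2)
Conditions: Zn(BH4)2, Et2O, −20 → 0 °C; aq. NH4Cl
Reagents that add atoms: none
Why: Chelation-controlled (Cram-chelate) hydride reduction: zinc bridges the carbonyl oxygen and the C8 aryloxy oxygen, hydride enters from the side of the C8 hydrogen, and the anti (erythro) alcohol results, which with (8S) is the (7R) carbinol of the target.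

**Compound list**

1 | veratraldehyde (3,4-dimethoxybenzaldehyde) | COc1ccc(C=O)cc1OC | starting material
2 | (R)-4-benzyl-3-propionyloxazolidin-2-one | CCC(=O)N1[C@H](Cc2ccccc2)COC1=O | starting material
3 | dibutylboron Z-enolate of 2 (not isolated) | C/C=C(\OB(CCCC)CCCC)N1[C@H](Cc2ccccc2)COC1=O | intermediate
4 | (4R)-4-benzyl-3-[(2R,3R)-3-(3,4-dimethoxyphenyl)-3-hydroxy-2-methylpropanoyl]oxazolidin-2-one | COc1ccc([C@H](O)[C@@H](C)C(=O)N2[C@H](Cc3ccccc3)COC2=O)cc1OC | intermediate
5 | (2R,3R)-3-(3,4-dimethoxyphenyl)-3-hydroxy-N-methoxy-N,2-dimethylpropanamide | COc1ccc([C@H](O)[C@@H](C)C(=O)N(C)OC)cc1OC | intermediate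
6 | (3R,4R)-4-(3,4-dimethoxyphenyl)-4-hydroxy-3-methylbutan-2-one | COc1ccc([C@H](O)[C@@H](C)C(C)=O)cc1OC | intermediate
7 | 4-(benzyloxy)-3-methoxybenzoic acid | COc1cc(C(=O)O)ccc1OCc1ccccc1 | starting material
8 | 4-(benzyloxy)-3-methoxybenzoyl chloride (not isolated) | COc1cc(C(Cl)=O)ccc1OCc1ccccc1 | intermediate
9 | (1R,2R)-1-(3,4-dimethoxyphenyl)-2-methyl-3-oxobutyl 4-(benzyloxy)-3-methoxybenzoate | COc1cc(C(=O)O[C@@H](c2ccc(OC)c(OC)c2)[C@@H](C)C(C)=O)ccc1OCc1ccccc1 | intermediate
10 | titanium-bound cis-2,3-diolate from ring closure of 9, drawn formally as its TiCl2 chelate, C4 and C5 as in 9 (not isolated) | COc1cc(C23O[C@@H](c4ccc(OC)c(OC)c4)[C@@H](C)C2(C)O[Ti](Cl)(Cl)O3)ccc1OCc1ccccc1 | intermediate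
11 | (4S,5R)-2-[4-(benzyloxy)-3-methoxyphenyl]-5-(3,4-dimethoxyphenyl)-3,4-dimethyl-4,5-dihydrofuran | COc1cc(C2O[C@@H](c3ccc(OC)c(OC)c3)[C@@H](C)C=2C)ccc1OCc1ccccc1 | intermediate
12 | 4-[(4S,5R)-5-(3,4-dimethoxyphenyl)-3,4-dimethyl-4,5-dihydrofuran-2-yl]-2-methoxyphenol (not isolated) | COc1cc(C2O[C@@H](c3ccc(OC)c(OC)c3)[C@@H](C)C=2C)ccc1O | intermediate
13 | 4-[(2S,3R,4S,5R)-5-(3,4-dimethoxyphenyl)-3,4-dimethyloxolan-2-yl]-2-methoxyphenol | COc1cc([C@H]2O[C@@H](c3ccc(OC)c(OC)c3)[C@@H](C)[C@H]2C)ccc1O | intermediate
14 | ethyl (R)-lactate | CCOC(=O)[C@@H](C)O | starting material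
15 | ethyl (2S)-2-{4-[(2S,3R,4S,5R)-5-(3,4-dimethoxyphenyl)-3,4-dimethyloxolan-2-yl]-2-methoxyphenoxy}propanoate | CCOC(=O)[C@H](C)Oc1ccc([C@H]2O[C@@H](c3ccc(OC)c(OC)c3)[C@@H](C)[C@H]2C)cc1OC | intermediate
16 | (2S)-2-{4-[(2S,3R,4S,5R)-5-(3,4-dimethoxyphenyl)-3,4-dimethyloxolan-2-yl]-2-methoxyphenoxy}-N-methoxy-N-methylpropanamide | CON(C)C(=O)[C@H](C)Oc1ccc([C@H]2O[C@@H](c3ccc(OC)c(OC)c3)[C@@H](C)[C@H]2C)cc1OC | intermediate
17 | 4-bromo-1,2-dimethoxybenzene | COc1ccc(Br)cc1OC | starting material
18 | 3,4-dimethoxyphenylmagnesium bromide (not isolated) | COc1ccc([Mg]Br)cc1OC | intermediate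
19 | (2S)-1-(3,4-dimethoxyphenyl)-2-{4-[(2S,3R,4S,5R)-5-(3,4-dimethoxyphenyl)-3,4-dimethyloxolan-2-yl]-2-methoxyphenoxy}propan-1-one | COc1ccc(C(=O)[C@H](C)Oc2ccc([C@H]3O[C@@H](c4ccc(OC)c(OC)c4)[C@@H](C)[C@H]3C)cc2OC)cc1OC | intermediate
20 | (1R,2S)-1-(3,4-dimethoxyphenyl)-2-{4-[(2S,3R,4S,5R)-5-(3,4-dimethoxyphenyl)-3,4-dimethyloxolan-2-yl]-2-methoxyphenoxy}propan-1-ol | COc1ccc([C@@H](O)[C@H](C)Oc2ccc([C@H]3O[C@@H](c4ccc(OC)c(OC)c4)[C@@H](C)[C@H]3C)cc2OC)cc1OC | target

**Step count and risks**

Total step count: 10. Longest linear sequence: 10 steps (1 and 2 to 20, steps 1–10); 7, 14 and 17 enter as purchased compounds.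

Steps most likely to fail:

Step 5 (carries the label). The titanium ketyl or residual Lewis-acidic titanium may expel the aroyloxy group, by β-elimination or by reductive cleavage of the benzylic C5–O bond, or ketone molecules may pair up intermolecularly faster than the ring closes. The fallback sets out from 9 and uses known chemistry to form the same C2=C3 bond and the same ring. Both carbonyl groups would be methylenated with Cp2TiMe2 (toluene, 70 °C) to give 1-(benzyloxy)-4-(1-{[(1R,2S)-1-(3,4-dimethoxyphenyl)-2,3-dimethylbut-3-en-1-yl]oxy}ethenyl)-2-methoxybenzene F1. Ring-closing enol ether–olefin metathesis of its two 1,1-disubstituted alkenes with the molybdenum alkylidene Mo(=CHCMe2Ph)(=N-2,6-iPr2C6H3)[OCMe(CF3)2]2 (benzene, 25–60 °C) would then expel ethene and rejoin the route at 11.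

Step 6. On palladium the double bond may migrate from C2=C3 toward C4 before hydrogen adds, which would erode C4 and the cis relationships, and the benzylic C–O bonds of ring A may undergo hydrogenolysis alongside the benzyl ether. The fallback sets out from 11 and separates the two reductions. The enol ether would first be saturated over Rh/Al2O3 (H2, EtOAc, rt), a catalyst far less prone to double-bond migration and benzylic C–O cleavage, to give (2S,3R,4S,5R)-2-[4-(benzyloxy)-3-methoxyphenyl]-5-(3,4-dimethoxyphenyl)-3,4-dimethyloxolane F2. The benzyl ether would then be removed by transfer hydrogenolysis (10% Pd/C, cyclohexa-1,4-diene, EtOH, rt), and the route is rejoined at 13.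

Step 10. The weakly basic aryloxy oxygen may chelate zinc poorly, so that open Felkin–Anh attack competes and the threo (7S) epimer forms. The fallback sets out from 19 and replaces substrate control by catalyst control: Corey–Bakshi–Shibata reduction with (R)-2-methyl-CBS-oxazaborolidine (cat.) and BH3·SMe2 in THF at −20 °C. On the usual model, with ring D as the large group, this delivers hydride to the Si face of the C7 carbonyl and gives 20 directly; it makes no new compound (F0).

**Further compounds**

F1 | step 5 | 1-(benzyloxy)-4-(1-{[(1R,2S)-1-(3,4-dimethoxyphenyl)-2,3-dimethylbut-3-en-1-yl]oxy}ethenyl)-2-methoxybenzene | C=C(O[C@@H](c1ccc(OC)c(OC)c1)[C@@H](C)C(C)=C)c1ccc(OCc2ccccc2)c(OC)c1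
F2 | step 6 | (2S,3R,4S,5R)-2-[4-(benzyloxy)-3-methoxyphenyl]-5-(3,4-dimethoxyphenyl)-3,4-dimethyloxolane | COc1cc([C@H]2O[C@@H](c3ccc(OC)c(OC)c3)[C@@H](C)[C@H]2C)ccc1OCc1ccccc1
F0 | step 10 | none | none
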